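# Dihydroptychantol A: ring C from a 5-acyl-2-pyrone and an aryl ethynyl ether

## The problem

Dihydroptychantol A (24) is a macrocyclic bis(bibenzyl). Its four benzene rings form one 18-membered ring in the order A–CH2CH2–B–O–C–CH2CH2–D–O–A. The large ring passes through ring A at two adjacent carbons, through rings B and D at 1,3-related carbons and through ring C at 1,4-related carbons. Ring A carries a free OH para to its ether oxygen, and ring B a free OH ortho to its ether oxygen. There is no stereocentre and no alkene, so no centre can control another, and the task reduces to connectivity, substitution pattern and one ring closure. The difficult bonds are the two diaryl ether C–O bonds: none of the aryl carbons involved has an activating group in the target, and the ring A oxygen is crowded by the ortho CH2CH2 chain. Four phenolic oxygens on rings A and B must be told apart, two ending as bridges and two as hydroxyls. The hydroquinone-type phenol of ring A and the catechol-type phenol of ring B oxidise easily under basic, aerobic or copper-containing conditions and should stay masked until the last step. The opening for the key step is ring C, which has four C–H positions and only two substituents: the oxygen from ring B at C1 and the bridge carbon at C4. If that bridge carbon is written as a ketone, ring C shows the para donor–acceptor pattern that C3 to C6 of a 5-acyl-2-pyrone and the two carbons of an aryloxyacetylene produce directly.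

## Retrosynthesis

**Unmasking (24 from 23).**
- Cut: the two O–CH3 bonds of the dimethyl ether 23 are cleaved last.
- Why methyl: unlike benzyl or silyl, it passes unchanged through hydrogenation, organolithium base, hot toluene, strong acid and hot carbonate. These two oxygens therefore need no protecting-group changes.
- Simplification: 23 has the same skeleton as 24 but no oxidisable phenol.
- Forward demand: the step only has to distinguish alkyl–O from aryl–O bonds, which Lewis-acidic demethylation does.

**Macrocycle (23 from 22).**
- Cut: the bond O(ring A)–C3(ring D).
- Against the neighbours: the B–O–C ether arrives with the key step anyway. Closing at either CH2–CH2 bridge would require two extra carbon functional groups to be carried through the whole sequence.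
- Simplification: this cut leaves the open-chain tetra-arene 22, whose ends are one phenol and one aryl bromide. Both groups are spectators in every earlier step.
- Forward demand: a copper-catalysed aryl ether closure at high dilution. The phenoxide is ortho-substituted but electron-rich, and the bromide is unactivated but unhindered. This is the most demanding conventional step of the plan.

**Oxidation-state adjustment (22 from 19).**
- No skeletal bond is cut. The benzylic CH2 next to ring C is written as a ketone and the ring A phenol as its methoxymethyl (MOM) ether.
- The ketone is not a detour, because it is the acceptor that the ring C construction needs.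
- MOM is preferred to benzyl at this oxygen. A benzyl group would forbid hydrogenation at the A–B bridge and would need a deprotection step of its own, whereas MOM falls in the same acid that drives the ionic hydrogenation.
- One operation should therefore take 19 through 20 and 21 to 22.

**Ring C (19 from 12 and 17).**
- Cut: with C1 as the oxygen-bearing carbon and C4 as the acyl-bearing carbon, the C1–C6 and C2–C3 bonds of ring C.
- Fragments: C3 to C6 return to the diene carbons of pyrone 17, and C1/C2 to the alkyne carbons of 12. The bridged lactone 18 lies between them.
- Against the neighbour: cutting the B–O–C ether bond would call for a second aryl ether coupling and a pre-made para-substituted arene. Here the ether oxygen travels in on the alkyne and both bridge carbons travel in on the pyrone.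
- Simplification: a four-ring ketone falls into a two-ring and a one-ring fragment of similar weight.
- Forward demand: para rather than meta orientation, and an alkyne that survives the temperature of the cycloaddition.

**Pyrone (17 from 14 and 16).**
- Cut: the C(=O)–CH2 bond.
- Against the neighbours: a cut between pyrone C5 and the carbonyl would need a metalated pyrone. A cut at CH2–aryl would need enolate arylation on a base-sensitive lactone.
- Simplification: acid chloride 14 is one step from coumalic acid 13, and zinc reagent 16 is one operation from dibromide 15.
- Forward demand: a nucleophile mild enough to ignore the lactone and C6, and a catalyst that takes the acyl chloride before the aryl bromide.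

**Ynol ether (12 from 8).**
- Cut: the O–C(sp) bond.
- Direct O-alkynylation of a phenol is not available. The two carbons are therefore added as a dichlorovinyl group (9), and the alkyne is released by elimination and halogen–metal exchange through 10 and 11.
- Simplification: the precursor 8 is a plain phenol.
- Forward demand: no halogen, carbonyl or acidic group elsewhere in the fragment, which holds for 9.

**A–B bridge (8 from 3 and 5).**
- Cut: the central C–C bond of the bridge, written as the alkene of 7. This gives phosphonium salt 3 (ylide 6) and aldehyde 5.
- Why ring B carries the phosphonium: the acid used to make the salt then never meets the MOM group.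
- Why ring B is benzylated: one hydrogenation both saturates the bridge and frees exactly the phenol needed for 9.
- Starting materials: 3 comes from commercial aldehyde 1 through alcohol 2, and 5 comes from commercial phenol 4.

## Roads not taken

Alternative 1:
- **Cut.** The bond between ring A and the CH2 of the A–B bridge is traced back to a bond from that CH2 to the oxygen-bearing ring A carbon. This turns the macrocycle into the 17-membered spiro 4-alkyl-4-aryloxycyclohexa-2,5-dienone A1.
- **Forward key step.** Acid protonates the dienone carbonyl and the CH2 shifts to the neighbouring ring carbon. The cation left behind is held by the aryloxy oxygen. Proton loss then aromatises ring A to the ring B monomethyl ether A2, with growth to 18 members.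
- **Merits.** The crowded A–O–D ether is made at an sp3 carbon. The two migration termini are equivalent, so there is no regiochemical question. The ring A hydroxyl emerges free, and only one methyl ether remains to be cleaved.
- **Weak points.**
  - A1 has to come from an oxidative dearomatisation in which a remote, weakly nucleophilic phenol captures the activated ring A carbon. This capture is macrocyclic and competes with solvent and with C-attack by three electron-rich rings.
  - In acid, A1 can also ionise by expelling the ring D phenol, a good leaving group, which reopens the ring.
  - A primary alkyl group migrates reluctantly.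
- **Comparison.** On paper the endgame is shorter and free of copper, and in that respect this road is better. Against this, the chosen plan has only one macrocyclic event, which is of an established reaction type, whereas this road stacks two macrocyclic steps without a close model.

Alternative 2:
- **Cut.** Two C–C bonds of ring A are cut, leading to the 2-aryloxyfuran A3 (rings D and C) and the terminal ynone A4 (ring B).
- **Forward key step.** A [4+2] addition joins the acyl-bearing alkyne carbon to the oxygenated furan carbon. The oxygen bridge then opens toward the aryloxy-stabilised cation, and tautomerisation gives the 4-aryloxyphenol A5 with the acyl bridge ortho to the ether.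
- **Merits.** The logic matches the chosen plan but is applied to the harder ether. The hindered A–O–D bond is never made by coupling, and the later ring closure falls on the less crowded B–O–C ether. In this respect the road is clearly better.
- **Weak points.**
  - A3 belongs to a labile class that is awkward to prepare and hydrolyses readily to a butenolide.
  - Furan cycloadditions are reversible and have no gas-releasing step to pull them forward.
  - A5 emerges with a free ring A hydroxyl, which must be masked before the ring B phenol can be coupled selectively.
  - The benzyl group has to be removed in the presence of an aryl bromide.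
- **Comparison.** The chosen plan offers components that are each two steps from stable compounds, a cycloaddition made irreversible by decarboxylation, and an open-chain precursor 22 with only one phenol. The price is the harder macrocyclic etherification.

Alternative 3:
- **Cut.** The same O(ring A)–C(ring D) bond as in the chosen plan is cut, but ring D is drawn below the aromatic oxidation level as the 3-chlorocyclohex-2-enone A6.
- **Forward key step.** The ring A phenoxide adds to the chlorine-bearing carbon and expels chloride, closing the ring to the racemic macrocyclic 3-aryloxycyclohexenone A7.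
- **Merits.** Addition–elimination needs no metal, tolerates a hindered phenoxide, runs at modest temperature and uses a more flexible chain end. For the closure itself it is probably the safer reaction.
- **Weak points.**
  - They come after the closure, because the carbonyl oxygen of A7 does not belong in the target.
  - Carbonyl reduction followed by acid is the classical way to eject the vinylogous ester oxygen, which here would cut the macrocycle open again.
  - Aromatisation with retention of the oxygen leaves an extra hydroxyl that costs sulfonylation and reduction.
  - A stereocentre is created only to be destroyed.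
  - The vinylogous ester exchange is reversible and can drift to oligomers.
  - The saturated ring D precursor needs its own multistep synthesis.
- **Comparison.** This road wins on the closing step and loses about three steps afterwards. The chosen plan closes with a harder reaction but reaches the target one step later.

Key step: step 10

Remark on the chemistry: 24 has no stereocentre and its macrocycle is taken to be conformationally mobile, so no descriptor is needed; 7 is carried on as an E/Z mixture because both isomers give 8, and 18 and 21 are racemic and transient.

## Steps

Step 1
Reactants: 1 3-(benzyloxy)-4-methoxybenzaldehyde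
Product: 2 [3-(benzyloxy)-4-methoxyphenyl]methanol
Conditions: NaBH4, MeOH, 0 °C
Reagents that add atoms: none
Why: Borohydride reduction of an aromatic aldehyde; the benzyl and methyl ethers are inert.

Step 2
Reactants: 2 [3-(benzyloxy)-4-methoxyphenyl]methanol
Product: 3 [3-(benzyloxy)-4-methoxybenzyl]triphenylphosphonium bromide
Conditions: PPh3·HBr, MeCN, reflux
Reagents that add atoms: triphenylphosphine hydrobromide, c1ccc(cc1)[PH+](c1ccccc1)c1ccccc1.[Br-]
Why: The para-methoxy group lets the benzylic alcohol ionise under the mild acidity of the salt, and the phosphine captures the benzylic electrophile, a routine direct alcohol-to-phosphonium conversion for alkoxybenzyl alcohols. The aryl benzyl ether tolerates this acidity.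

Step 3
Reactants: 4 2-hydroxy-5-methoxybenzaldehyde
Product: 5 5-methoxy-2-(methoxymethoxy)benzaldehyde
Conditions: MOMCl, K2CO3, acetone, 0 °C to rt
Reagents that add atoms: chloromethyl methyl ether, COCCl
Why: Williamson-type O-alkylation of the phenoxide. MOM is chosen because it resists base, hydrogenation, butyllithium and heat but falls in the acid of step 11.

Step 4
Reactants: 3 [3-(benzyloxy)-4-methoxybenzyl]triphenylphosphonium bromide; 5 5-methoxy-2-(methoxymethoxy)benzaldehyde
Product: 7 3-(benzyloxy)-4,5'-dimethoxy-2'-(methoxymethoxy)stilbene (E/Z mixture), via ring B benzylidenephosphorane 6 (not isolated)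
Conditions: KOtBu, THF, 0 °C; then 5, 0 °C to rt
Reagents that add atoms: none
Why: Wittig olefination of a semi-stabilised benzylic ylide with a non-enolisable aldehyde. The alkene geometry does not matter because step 5 removes it.

Step 5
Reactants: 7 3-(benzyloxy)-4,5'-dimethoxy-2'-(methoxymethoxy)stilbene
Product: 8 3-hydroxy-4,5'-dimethoxy-2'-(methoxymethoxy)bibenzyl
Conditions: H2 (1 atm), 10% Pd/C, EtOAc–EtOH, rt
Reagents that add atoms: none
Why: Catalytic hydrogenation saturates the stilbene and hydrogenolyses the aryl benzyl ether in one operation, freeing only the ring B phenol. MOM and methyl ethers are untouched under neutral conditions.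

Step 6
Reactants: 8 3-hydroxy-4,5'-dimethoxy-2'-(methoxymethoxy)bibenzyl
Product: 9 3-[(E)-1,2-dichlorovinyloxy]-4,5'-dimethoxy-2'-(methoxymethoxy)bibenzyl
Conditions: Cl2C=CHCl, K2CO3, DMF, 70 °C
Reagents that add atoms: trichloroethylene, ClC=C(Cl)Cl
Why: The base eliminates HCl from trichloroethylene to give transient dichloroacetylene, and the phenoxide adds to it in anti fashion; this is the standard preparation of aryl (E)-1,2-dichlorovinyl ethers. Compound 8 offers a single nucleophilic site.

Step 7
Reactants: 9 3-[(E)-1,2-dichlorovinyloxy]-4,5'-dimethoxy-2'-(methoxymethoxy)bibenzyl
Product: 12 3-(ethynyloxy)-4,5'-dimethoxy-2'-(methoxymethoxy)bibenzyl, via chloroethynyl ether 10 (not isolated), via lithium aryloxyacetylide 11 (not isolated)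
Conditions: n-BuLi (2.5 equiv), THF, −78 to −40 °C; then H2O, −78 °C; neutral work-up, Et3N-deactivated silica
Reagents that add atoms: none
Why: Vinyl deprotonation and loss of LiCl give 10, chlorine–lithium exchange gives 11 and water protonates it, the established dichlorovinyl ether route to terminal ynol ethers. The fragment holds no halide or carbonyl group, and any aryllithium formed next to the MOM group is simply reprotonated in the quench.

Step 8
Reactants: 13 coumalic acid (2-oxo-2H-pyran-5-carboxylic acid)
Product: 14 coumalyl chloride (2-oxo-2H-pyran-5-carbonyl chloride)
Conditions: SOCl2, reflux; evaporate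
Reagents that add atoms: thionyl chloride, O=S(Cl)Cl
Why: Standard acid chloride formation; the pyrone ring is stable to acidic, non-nucleophilic conditions.

Step 9
Reactants: 15 3-bromobenzyl bromide; 14 coumalyl chloride
Product: 17 5-[(3-bromophenyl)acetyl]-2H-pyran-2-one, via (3-bromobenzyl)zinc bromide 16 (not isolated)
Conditions: 15, Zn dust, LiCl, THF, 0 °C; then 14, Pd(PPh3)4 (5 mol %), THF, 0 °C to rt
Reagents that add atoms: none
Why: Zinc inserts into the benzylic C–Br bond far faster than into the aryl C–Br bond, and the Negishi acylation relies on the acyl chloride adding to zerovalent palladium well before an aryl bromide does at this temperature. The organozinc is too mild to open the lactone, and 2-pyrones are known to survive palladium-catalysed couplings.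

Step 10
Reactants: 12 3-(ethynyloxy)-4,5'-dimethoxy-2'-(methoxymethoxy)bibenzyl; 17 5-[(3-bromophenyl)acetyl]-2H-pyran-2-one
Product: 19 2-(3-bromophenyl)-1-[4-(2-methoxy-5-{2-[5-methoxy-2-(methoxymethoxy)phenyl]ethyl}phenoxy)phenyl]ethanone, via bridged bicyclic lactone 18 (not isolated)
Conditions: 17 (1.3 equiv), BHT (cat.), PhMe, reflux, Ar
Reagents that add atoms: none
Why: This is an inverse-electron-demand Diels–Alder reaction of a 2-pyrone with an electron-rich alkyne followed by cycloreversion, the reaction type that converts coumalate esters into para-substituted benzoates with ynamines, alkoxyalkynes and ketene acetals. The terminal carbon of 12 carries the largest HOMO coefficient, and C6 of 17 is the most electrophilic diene carbon, being β to the C5 ketone and δ to the lactone carbonyl, so these two atoms bond first in a strongly asynchronous transition state and the oxygen-bearing alkyne carbon closes onto C3. Ring C is thus closed by an intermolecular [4+2] addition that forms the C6–CH and C3–C(OAr) bonds and gives the 2-oxabicyclo[2.2.2]octadienone 18. Lactone 18 expels CO2 by retro-[4+2] at the reaction temperature, which makes the sequence irreversible and delivers the benzene ring without an oxidant. The selectivity needed is para against meta orientation, and it is secured because both carbonyl groups of 17 polarise the diene in the same sense while the alkyne has a single donor. The two bridgehead stereocentres of 18 vanish with the CO2, so no stereocentre has to be controlled. An aryl ynol ether has no β-hydrogen on its oxygen substituent and cannot fragment to a ketene on heating as alkyl ynol ethers do, and the bromide, MOM and methyl ethers are spectators.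

Step 11
Reactants: 19 2-(3-bromophenyl)-1-[4-(2-methoxy-5-{2-[5-methoxy-2-(methoxymethoxy)phenyl]ethyl}phenoxy)phenyl]ethanone
Product: 22 2-[2-(3-{4-[2-(3-bromophenyl)ethyl]phenoxy}-4-methoxyphenyl)ethyl]-4-methoxyphenol, via ketophenol 20 (not isolated), via racemic carbinol 21 (not isolated)
Conditions: Et3SiH (6 equiv), CF3CO2H–CH2Cl2 (1:1), 0 °C to rt
Reagents that add atoms: none
Why: Ionic hydrogenation of an aryl ketone: hydride transfer to the protonated ketone gives 21, which ionises to a cation stabilised by the para-aryloxy group and is reduced again to CH2. The same acid cleaves the aryl MOM acetal with the phenol as leaving group, and the excess silane, a better nucleophile than any arene present, reduces the methoxymethyl cation to dimethyl ether. The aryl bromide, diaryl ether and methyl ethers are inert.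

Step 12
Reactants: 22 2-[2-(3-{4-[2-(3-bromophenyl)ethyl]phenoxy}-4-methoxyphenyl)ethyl]-4-methoxyphenol
Product: 23 dihydroptychantol A dimethyl ether (18-membered macrocycle)
Conditions: CuCl (0.5 equiv), 2,2,6,6-tetramethylheptane-3,5-dione (0.25 equiv), Cs2CO3, NMP, 120 °C, Ar, syringe-pump addition (final 2 mM)
Reagents that add atoms: none
Why: Intramolecular Ullmann diaryl ether synthesis; diketone-ligated copper catalysts couple electron-rich, ortho-substituted phenoxides with unactivated aryl bromides, and macrocyclic Ullmann closures of cyclophane diaryl ethers are established. Compound 22 has one phenol and one halide, and pseudo-high dilution favours the 18-membered ring over oligomers.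

Step 13
Reactants: 23 dihydroptychantol A dimethyl ether
Product: 24 dihydroptychantol A
Conditions: BBr3, CH2Cl2, −78 °C to rt; then H2O
Reagents that add atoms: none
Why: BBr3 cleaves both aryl methyl ethers by bromide attack on the methyl carbon of the boron-complexed ether. The diaryl ethers offer no sp3 carbon for that attack and remain intact.

## Compound list

1 | 3-(benzyloxy)-4-methoxybenzaldehyde | COc1ccc(C=O)cc1OCc1ccccc1 | starting material
2 | [3-(benzyloxy)-4-methoxyphenyl]methanol | COc1ccc(CO)cc1OCc1ccccc1 | intermediate
3 | [3-(benzyloxy)-4-methoxybenzyl]triphenylphosphonium bromide | COc1ccc(C[P+](c2ccccc2)(c2ccccc2)c2ccccc2)cc1OCc1ccccc1.[Br-] | intermediate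
4 | 2-hydroxy-5-methoxybenzaldehyde | COc1ccc(O)c(C=O)c1 | starting material
5 | 5-methoxy-2-(methoxymethoxy)benzaldehyde | COCOc1ccc(OC)cc1C=O | intermediate
6 | ring B benzylidenephosphorane (ylide of 3, not isolated) | COc1ccc([CH-][P+](c2ccccc2)(c2ccccc2)c2ccccc2)cc1OCc1ccccc1 | intermediate
7 | 3-(benzyloxy)-4,5'-dimethoxy-2'-(methoxymethoxy)stilbene, E/Z mixture | COCOc1ccc(OC)cc1C=Cc1ccc(OC)c(OCc2ccccc2)c1 | intermediate
8 | 3-hydroxy-4,5'-dimethoxy-2'-(methoxymethoxy)bibenzyl | COCOc1ccc(OC)cc1CCc1ccc(OC)c(O)c1 | intermediate
9 | 3-[(E)-1,2-dichlorovinyloxy]-4,5'-dimethoxy-2'-(methoxymethoxy)bibenzyl | Cl/C=C(/Cl)Oc1cc(CCc2cc(OC)ccc2OCOC)ccc1OC | intermediate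
10 | 3-(chloroethynyloxy)-4,5'-dimethoxy-2'-(methoxymethoxy)bibenzyl (not isolated) | ClC#COc1cc(CCc2cc(OC)ccc2OCOC)ccc1OC | intermediate
11 | lithium aryloxyacetylide of 12 (not isolated) | [Li]C#COc1cc(CCc2cc(OC)ccc2OCOC)ccc1OC | intermediate
12 | 3-(ethynyloxy)-4,5'-dimethoxy-2'-(methoxymethoxy)bibenzyl | C#COc1cc(CCc2cc(OC)ccc2OCOC)ccc1OC | intermediate
13 | coumalic acid | O=C1C=CC(=CO1)C(=O)O | starting material
14 | coumalyl chloride | O=C1C=CC(=CO1)C(=O)Cl | intermediate
15 | 3-bromobenzyl bromide | BrCc1cccc(Br)c1 | starting material
16 | (3-bromobenzyl)zinc bromide (not isolated) | Br[Zn]Cc1cccc(Br)c1 | intermediate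
17 | 5-[(3-bromophenyl)acetyl]-2H-pyran-2-one | O=C1C=CC(=CO1)C(=O)Cc1cccc(Br)c1 | intermediate
18 | racemic 2-oxabicyclo[2.2.2]octa-5,7-dien-3-one adduct of 12 and 17 (aryloxy on the alkene carbon next to the bridgehead that bears the lactone C=O, acyl on the alkene carbon next to the bridgehead that bears the lactone O; not isolated) | O=C1OC2C=C(Oc3cc(CCc4cc(OC)ccc4OCOC)ccc3OC)C1C=C2C(=O)Cc1cccc(Br)c1 | intermediate
19 | 2-(3-bromophenyl)-1-[4-(2-methoxy-5-{2-[5-methoxy-2-(methoxymethoxy)phenyl]ethyl}phenoxy)phenyl]ethanone | O=C(Cc1cccc(Br)c1)c1ccc(Oc2cc(CCc3cc(OC)ccc3OCOC)ccc2OC)cc1 | intermediate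
20 | 2-(3-bromophenyl)-1-(4-{5-[2-(2-hydroxy-5-methoxyphenyl)ethyl]-2-methoxyphenoxy}phenyl)ethanone (not isolated) | O=C(Cc1cccc(Br)c1)c1ccc(Oc2cc(CCc3cc(OC)ccc3O)ccc2OC)cc1 | intermediate
21 | racemic 2-(3-bromophenyl)-1-(4-{5-[2-(2-hydroxy-5-methoxyphenyl)ethyl]-2-methoxyphenoxy}phenyl)ethanol (not isolated) | OC(Cc1cccc(Br)c1)c1ccc(Oc2cc(CCc3cc(OC)ccc3O)ccc2OC)cc1 | intermediate
22 | 2-[2-(3-{4-[2-(3-bromophenyl)ethyl]phenoxy}-4-methoxyphenyl)ethyl]-4-methoxyphenol | Brc1cccc(CCc2ccc(Oc3cc(CCc4cc(OC)ccc4O)ccc3OC)cc2)c1 | intermediate
23 | dihydroptychantol A dimethyl ether | COc1ccc2c(c1)CCc1ccc(OC)c(c1)Oc1ccc(cc1)CCc1cccc(c1)O2 | intermediate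
24 | dihydroptychantol A | Oc1ccc2c(c1)CCc1ccc(O)c(c1)Oc1ccc(cc1)CCc1cccc(c1)O2 | target

## Step count and risks

Total: 13 steps. Longest linear sequence: 10 steps (steps 1, 2, 4, 5, 6, 7, 10, 11, 12, 13, starting from 1).

**Step 10 (key step).**
- What may go wrong:
  - The ynol ether may polymerise or hydrate at the temperature the cycloaddition needs, because an aryloxy group is a weaker donor than an amino or alkoxy group.
  - The polar intermediate may close through the ketone oxygen (oxadiene mode) instead of through C3.
  - Para selectivity may erode.
- Fallback, leaving from 8 and rejoining at 22: the ether is made by nucleophilic aromatic substitution instead of ring synthesis.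
  - Phenol 8 and 4-fluorobenzaldehyde (K2CO3, DMF, 130 °C) should give 4-(2-methoxy-5-{2-[5-methoxy-2-(methoxymethoxy)phenyl]ethyl}phenoxy)benzaldehyde F1.
  - Zinc reagent 16 adds to the aldehyde (THF, rt) to give the racemic MOM-protected carbinol F2.
  - The conditions of step 11 ionise, reduce and deprotect F2 to 22.

**Step 12.**
- What may go wrong:
  - Intermolecular coupling to oligomers and reductive loss of bromine may compete, since activation of the unactivated bromide is slow and the phenoxide is ortho-hindered.
  - Traces of air may oxidise the electron-rich phenoxide.
- Fallback, leaving from 22 and rejoining at 23: the polarity of the closure is changed to an oxidative coupling near room temperature.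
  - Miyaura borylation (B2pin2, PdCl2(dppf), KOAc, dioxane, 80 °C) gives the phenolic aryl pinacol boronate F3.
  - A Chan–Lam closure with divalent copper (Cu(OAc)2, pyridine, 4 Å sieves, O2, MeCN, high dilution) gives 23.

**Step 9.**
- What may go wrong:
  - Wurtz-type homocoupling may occur during zinc insertion.
  - The organometallic may attack C6 of the pyrone.
  - The acylpalladium species may decarbonylate.
  - The doubly activated CH2 of the product may enolise and self-condense on isolation.
- Fallback, leaving from 12 and rejoining at 19: the same ring construction is run with the best-behaved pyrone and the bridge is attached afterwards.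
  - Compound 12 and commercial methyl coumalate (PhMe, reflux) give methyl 4-(2-methoxy-5-{2-[5-methoxy-2-(methoxymethoxy)phenyl]ethyl}phenoxy)benzoate F4.
  - MeNH(OMe)·HCl and i-PrMgCl (THF, −20 °C) give the N-methoxy-N-methylamide F5.
  - Purchased 3-bromobenzylmagnesium bromide solution (Et2O–THF, 0 °C) converts F5 into 19.

**Step 7.**
- What may go wrong:
  - The terminal ynol ether may hydrate on silica or polymerise on concentration.
  - Chlorine–lithium exchange may be incomplete.
- Fallback, leaving from 9 and rejoining at 22: no terminal ynol ether is handled.
  - Acetylide 11 is quenched with Me3SiCl to give the chromatography-stable trimethylsilylethynyl ether F6.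
  - F6 reacts with 17 (xylene, 140 °C) with the silicon-bearing carbon still the nucleophilic terminus. This gives the ring C silylated ketone F7, with SiMe3 ortho to the aryloxy group.
  - The acid of step 11 then protodesilylates at the oxygen-activated ipso carbon while it reduces the ketone and removes MOM, giving 22.

**Step 11.**
- What may go wrong:
  - The methoxymethyl cation may alkylate the electron-rich rings before the silane intercepts it.
  - The acetal may be reduced to a methyl ether on the ring A oxygen.
  - The reaction may stall at the carbinol or trifluoroacetate stage.
- Fallback, leaving from 19 and rejoining at 22: the deoxygenation is made cation-free and the deprotection is separated from it.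
  - TsNHNH2 (EtOH, reflux) gives the tosylhydrazone F8.
  - Catecholborane followed by NaOAc (CHCl3, reflux) reduces F8 through the diazene to the MOM-protected bromide F9.
  - HCl in MeOH (40 °C), where the solvent traps the acetal carbon, releases 22.

## Further compounds

F1 | step 10 | 4-(2-methoxy-5-{2-[5-methoxy-2-(methoxymethoxy)phenyl]ethyl}phenoxy)benzaldehyde | O=Cc1ccc(Oc2cc(CCc3cc(OC)ccc3OCOC)ccc2OC)cc1
F2 | step 10 | racemic 2-(3-bromophenyl)-1-[4-(2-methoxy-5-{2-[5-methoxy-2-(methoxymethoxy)phenyl]ethyl}phenoxy)phenyl]ethanol | OC(Cc1cccc(Br)c1)c1ccc(Oc2cc(CCc3cc(OC)ccc3OCOC)ccc2OC)cc1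
F3 | step 12 | pinacol boronate of 22 (Bpin in place of Br) | CC1(C)OB(OC1(C)C)c1cccc(CCc2ccc(Oc3cc(CCc4cc(OC)ccc4O)ccc3OC)cc2)c1
F4 | step 9 | methyl 4-(2-methoxy-5-{2-[5-methoxy-2-(methoxymethoxy)phenyl]ethyl}phenoxy)benzoate | COC(=O)c1ccc(Oc2cc(CCc3cc(OC)ccc3OCOC)ccc2OC)cc1
F5 | step 9 | N-methoxy-N-methyl-4-(2-methoxy-5-{2-[5-methoxy-2-(methoxymethoxy)phenyl]ethyl}phenoxy)benzamide | CON(C)C(=O)c1ccc(Oc2cc(CCc3cc(OC)ccc3OCOC)ccc2OC)cc1
F6 | step 7 | 3-[(trimethylsilyl)ethynyloxy]-4,5'-dimethoxy-2'-(methoxymethoxy)bibenzyl | C[Si](C)(C)C#COc1cc(CCc2cc(OC)ccc2OCOC)ccc1OC
F7 | step 7 | 19 bearing SiMe3 on ring C ortho to the aryloxy group and meta to the acyl group | O=C(Cc1cccc(Br)c1)c1ccc(Oc2cc(CCc3cc(OC)ccc3OCOC)ccc2OC)c([Si](C)(C)C)c1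
F8 | step 11 | tosylhydrazone of 19 | Cc1ccc(cc1)S(=O)(=O)NN=C(Cc1cccc(Br)c1)c1ccc(Oc2cc(CCc3cc(OC)ccc3OCOC)ccc2OC)cc1
F9 | step 11 | MOM ether of 22 | Brc1cccc(CCc2ccc(Oc3cc(CCc4cc(OC)ccc4OCOC)ccc3OC)cc2)c1
A1 | alternative 1 | 17-membered spiro 4-alkyl-4-aryloxycyclohexa-2,5-dienone | O=C1C=CC2(C=C1)CCc1ccc(OC)c(c1)Oc1ccc(cc1)CCc1cccc(c1)O2
A2 | alternative 1 | dihydroptychantol A ring B methyl ether | Oc1ccc2c(c1)CCc1ccc(OC)c(c1)Oc1ccc(cc1)CCc1cccc(c1)O2
A3 | alternative 2 | 2-{3-[2-(4-bromophenyl)ethyl]phenoxy}furan | Brc1ccc(CCc2cccc(Oc3ccco3)c2)cc1
A4 | alternative 2 | 1-[3-(benzyloxy)-4-methoxyphenyl]but-3-yn-2-one | C#CC(=O)Cc1ccc(OC)c(OCc2ccccc2)c1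
A5 | alternative 2 | ring A phenol with aryl ether and acyl bridge | Oc1ccc(Oc2cccc(CCc3ccc(Br)cc3)c2)c(c1)C(=O)Cc1ccc(OC)c(OCc2ccccc2)c1
A6 | alternative 3 | racemic open-chain 3-chlorocyclohex-2-enone phenol | COc1ccc(O)c(c1)CCc1ccc(OC)c(c1)Oc1ccc(cc1)CCC1CC(Cl)=CC(=O)C1
A7 | alternative 3 | racemic macrocyclic 3-aryloxycyclohexenone | COc1ccc2c(c1)CCc1ccc(OC)c(c1)Oc1ccc(cc1)CCC1CC(=CC(=O)C1)O2
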